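**Plan**

- Retrosynthesis: the N1–CH3 bond and the C4 carbonyl of the target are traced back to a 4-ethoxyquinoline. Its nitrogen ring is cut at C2–C3 and at C4–C4a, and the remaining N1–C2 bond is an amide bond.
- Enabling feature: C2 with its tetradecyl chain is an amide-level carbon on N1. C3, C4 and the C4 oxygen correspond to the two carbons and the oxygen of an alkoxyacetylene, and C4a is an ortho carbon of the N-aryl ring.
- Forward: aniline 1 and pentadecanoyl chloride 2 give anilide 3. Anilide 3 is condensed with ethoxyacetylene 4 after Tf2O activation (nitrilium 5), which closes the nitrogen ring of quinoline 6; the benzo ring comes from aniline.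
- N-Methylation to salt 7 and displacement of ethoxide by hydroxide then give target 8.
- Stereochemistry: the target has no stereocentre and no stereogenic double bond, so nothing has to be set.

Key step: step 2

Remark: the SMILES is read as achiral 1-methyl-2-tetradecylquinolin-4(1H)-one. Pentadecanoyl chloride and ethoxyacetylene (as a solution in hexanes) are taken as commercial.

**Route**

Step 1
Reactants: 1 aniline; 2 pentadecanoyl chloride
Product: 3 N-phenylpentadecanamide
Conditions: 2 M aq. NaOH, CH2Cl2, 0 °C to rt; recrystallisation
Reagents that add atoms: none
Why: Schotten–Baumann N-acylation, in which aniline in the organic phase outcompetes hydroxide for the lipophilic acid chloride while aqueous NaOH takes up the HCl and keeps the amine free.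

Step 2
Reactants: 3 N-phenylpentadecanamide; 4 ethoxyacetylene
Product: 6 4-ethoxy-2-tetradecylquinoline, via N-phenylpentadecanenitrilium triflate 5 (not isolated)
Conditions: Tf2O (1.1 equiv), 2-chloropyridine (1.2 equiv), CH2Cl2, −78 °C to 0 °C; then 4 (2 equiv, in hexanes), 0 °C to rt; basic aqueous work-up
Reagents that add atoms: triflic anhydride, FC(F)(F)S(=O)(=O)OS(=O)(=O)C(F)(F)F (its atoms stay only in the counter-ion of 5, none in 6)
Why: Tf2O sulfonylates the amide oxygen and 2-chloropyridine, too weakly nucleophilic to bind the electrophile irreversibly, removes the N–H proton, so that nitrilium triflate 5 (in equilibrium with its 2-chloropyridine adduct) is the electrophile. The ynol ether 4 adds through its unsubstituted, oxygen-activated carbon to the nitrilium carbon, forming C2–C3 and leaving an ethoxy-stabilised ketenium (vinyl) cation at C4. An ortho carbon of the N-phenyl ring captures this cation to form C4–C4a, a six-membered Friedel–Crafts closure that is 6-endo with respect to the C3=C4 bond and can equally be read as a cationic 6π aza-electrocyclisation, and proton loss aromatises the new pyridine ring. The closest known reaction type is the Tf2O/2-chloropyridine condensation of N-aryl and N-vinyl amides with alkynes, ynamides and alkoxyacetylenes to quinolines and pyridines. No stereocentre arises; the step needs regioselective alkyne addition, secured by the oxygen lone pair that makes only the terminal carbon of 4 nucleophilic and so places oxygen at C4, and the two ortho positions of the unsubstituted N-phenyl ring are equivalent. Chemoselectivity against α-deprotonation of the chain methylene is secured by the low temperature and the weak base, and any ketenimine formed should be re-protonated to 5 by the pyridinium triflate.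

Step 3
Reactants: 6 4-ethoxy-2-tetradecylquinoline
Product: 7 4-ethoxy-1-methyl-2-tetradecylquinolin-1-ium triflate
Conditions: MeOTf (1.2 equiv), CH2Cl2, 0 °C to rt; trituration with Et2O
Reagents that add atoms: methyl triflate, COS(=O)(=O)C(F)(F)F
Why: Menshutkin-type N-alkylation, in which the ring nitrogen, made more electron-rich by the 4-ethoxy donor, is the only site nucleophilic enough for MeOTf; the reagent is reactive enough to overcome the flanking C2 chain and peri C8–H, and the non-nucleophilic triflate leaves the ethyl ether intact.

Step 4
Reactants: 7 4-ethoxy-1-methyl-2-tetradecylquinolin-1-ium triflate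
Product: 8 1-methyl-2-tetradecylquinolin-4(1H)-one
Conditions: 1 M aq. NaOH (3 equiv), THF, rt to 50 °C
Reagents that add atoms: sodium hydroxide, [Na+].[OH-]
Why: Addition–elimination (SNAr type) at C4 of the N-methylquinolinium: hydroxide adds to the vinylogous imidate carbon, ethoxide leaves and the 4-hydroxyquinolinium loses its O–H proton to give the neutral 4-quinolone, whereas addition at the alkylated C2 is reversible and unproductive.

**Compound list**

1 | aniline | Nc1ccccc1 | starting material
2 | pentadecanoyl chloride | CCCCCCCCCCCCCCC(=O)Cl | starting material
3 | N-phenylpentadecanamide | CCCCCCCCCCCCCCC(=O)Nc1ccccc1 | intermediate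
4 | ethoxyacetylene (ethoxyethyne) | C#COCC | starting material
5 | N-phenylpentadecanenitrilium triflate | CCCCCCCCCCCCCCC#[N+]c1ccccc1.[O-]S(=O)(=O)C(F)(F)F | intermediate (not isolated)
6 | 4-ethoxy-2-tetradecylquinoline | CCCCCCCCCCCCCCc1cc(OCC)c2ccccc2n1 | intermediate
7 | 4-ethoxy-1-methyl-2-tetradecylquinolin-1-ium triflate | CCCCCCCCCCCCCCc1cc(OCC)c2ccccc2[n+]1C.[O-]S(=O)(=O)C(F)(F)F | intermediate
8 | 1-methyl-2-tetradecylquinolin-4(1H)-one | CCCCCCCCCCCCCCc1cc(=O)c2ccccc2n1C | target

**Step count**

Total steps: 4. Longest linear sequence: 4 steps (1 or 2 → 3 → 6 → 7 → 8).

**Steps most likely to fail**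

Step 2. The activated amide may be lost through α-deprotonation at the chain methylene to a ketenimine that oligomerises. The acid-sensitive ynol ether may also polymerise or be hydrated by the pyridinium triflate before it intercepts the electrophile, so that C2–C3 bond formation stalls. The fallback sets out from 2 and comes back to the route at 8. Acid chloride 2 acylates commercial 1-[2-(methylamino)phenyl]ethanone (pyridine, catalytic DMAP, CH2Cl2, reflux) to give N-(2-acetylphenyl)-N-methylpentadecanamide F1. A Camps cyclisation (KOt-Bu, t-BuOH/THF, 60–80 °C) then lets the more acidic methyl-ketone enolate attack the anilide carbonyl. Loss of water closes the nitrogen ring through C2–C3 and should give 8 directly, with the N-methyl group already in place.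

Step 4. Hydroxide may act as a base on the C2 α-methylene, giving an anhydro-base (enamine) that oxidises or condenses, or may add reversibly at C2, so that displacement at C4 becomes slow. The fallback sets out from 7 and comes back at 8; it makes no new compound (F0). The O–CH2 bond is broken in place of the C4–O bond, by non-basic SN2 de-ethylation with LiCl in DMF at 100–120 °C. Chloride attacks the ethyl group of the oxonium-like ether and the quinolone is released with its original oxygen.

Step 3. Quaternisation may stall because N1 is flanked by the C2 chain and the peri C8–H, or because triflic acid from adventitious hydrolysis of MeOTf protonates the quinoline. The fallback sets out from 6 and comes back at 8, bypassing 7. The ethyl ether is cleaved first (48% aq. HBr, AcOH, reflux) to give 2-tetradecylquinolin-4(1H)-one F2. Its ambident anion is then methylated with MeI and K2CO3 in DMF, where N-methylation is expected to predominate over the competing O-methylation.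

**Further compounds**

F1 | step 2 | N-(2-acetylphenyl)-N-methylpentadecanamide | CCCCCCCCCCCCCCC(=O)N(C)c1ccccc1C(C)=O
F0 | step 4 | none | none
F2 | step 3 | 2-tetradecylquinolin-4(1H)-one | CCCCCCCCCCCCCCc1cc(=O)c2ccccc2[nH]1
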